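(All runs were generated by integration from invented constants; noise was put on by code.)

0.0512 mM/h of target in the zeta run and 0.0495 mM/h in the beta run: these slopes over the later readings give the quick number requested, although the beta run was charged with 18 mM of solid substrate against 8 mM in the zeta run.

in all of them: gas phase 3.8 mM (held)

|  | solid substrate | remark | time |
|---|---|---|---|
| zeta | 8 mM | run made earlier |  |
| beta | 18 mM | run made earlier |  |
| flask | 12 mM |  | 30 h |

- zeta (time / h: target / %, solid substrate / %): 3.00: 0.4, 96.8; 6.00: 2.2, 95.6; 15.0: 7.0, 90.8; 40.0: 23.0, 74.8
- beta (time / h: target / %, solid substrate / %): 5.00: 0, 97.6; 12.0: 2.4, 96.4; 25.0: 6.1, 92.2; 40.0: 10.1, 88.2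

(standard deviation of a reading: 0.5 percentage points)

- as a solid, counted per litre of solution: solid substrate
- at the start none of the gas is dissolved
- on the list of suspects stand: gas phase <-> dissolved gas; starting material + dissolved gas -> target; dissolved gas <-> dormant form; solid substrate <-> starting material
- at the start none of the solid substrate is in solution

- target at 30 h, in percent of the solid substrate charged
- the change that raises the amount of target at 30 h, in percent of the solid substrate charged most ("none" if none brings more than 2 percentage points) (midnight / autumn / dawn / noon / none)
- amount of target at 30 h, in percent of the solid substrate charged, after midnight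

- midnight: doubling the solubility of the solid substrate, all else as stated
- autumn: doubling the transfer coefficient of the gas phase, all else as stated
- dawn: doubling the dissolution coefficient of the solid substrate, all else as stated
- noon: doubling the saturation concentration of gas phase, all else as stated

Counted in mM, the target at 40.0 h reads 1.84 mM in the zeta run and 1.82 mM in the beta run, so between these two runs the output is zero-order in the charge. The quantity to carry is the plateau rate r, the mean of both slopes in mM of target per hour, 0.0504 mM/h. The lag t_L, the start-up time that r leaves over at the last reading, comes to 3.67 h. My own reckoning for the flask, r(t − t_L) over its charge of 12 mM, gives 11.0% at 30 h. Both runs held the gas at 3.8 mM, so this reckoning names no best change.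

The forecast gives 10.9%, then 20.5% after midnight, and chooses noon: “Noon is the safer choice because it helps even if gas transfer is limiting”.

The flask gives 10.8%, and 20.8% after midnight. The best change is midnight, adding 10 percentage points against 4.9 points for noon.

    gas phase ⇌ dissolved gas, rate k1*(csat - [dissolved gas]) (kL = 0.00350 /min)
    starting material + dissolved gas → target (k = 1.80 /M/min)
    dissolved gas ⇌ dormant form (K = 12.0, k = 0.00360 /min)
    solid substrate ⇌ starting material, rate k4*(cs4 - [starting material]) while solid is left; crystals form when [starting material] > cs4 (solubility = 0.390 mM, k = 0.00480 /min)

The low solubility of starting material, together with the time given, holds this flask down: without that solubility limit the target reaches 95.1%, and ten times as long gives 100%, against 10.8%. Removing the drag of gas transfer, one part of the shortfall, reaches 15.7%. On the neighbouring flask, the same charge read at 8.0 h, r(t − t_L) gives 1.82%; the computed result is 1.97%.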